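**Retrosynthetic overview**
1. Target ⇐ Suzuki coupling (C5 propenyl) and MOM removal from a 5‑bromo‑2‑aryl‑3‑methyl‑2,3‑dihydrobenzofuran.
2. The dihydrofuran ring (the only ring formed) ⇐ intramolecular oxa‑Michael (1,6‑) addition of the ring‑A phenoxide to a p‑quinone methide, unmasked by fluoride from a bis‑TBS benzylic acetate; the fixed C3 centre directs trans, and the freed 4'‑OH is then methylated.
3. Benzylic acetate ⇐ ring‑B aryllithium + (S)‑2‑arylpropanal of ring A (convergent union, acetate trapped in the same flask).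
4. (S)‑Aldehyde ⇐ Evans methylation of an arylacetyl oxazolidinone ⇐ one‑carbon homologation of 5‑bromo‑o‑vanillin.
5. Ring‑B aryl bromide ⇐ o‑vanillin (benzyl protection, Dakin, MOM, hydrogenolysis, para‑bromination, TBS).

Assumption: 5‑bromo‑o‑vanillin, o‑vanillin, (S)‑4‑benzyloxazolidin‑2‑one and (E)‑propenylboronic acid pinacol ester are bought; the target is (2S,3S), trans (benzofuran numbering, ring B primed).

**Route**

Step 1
Reactants: 1 5-bromo-2-hydroxy-3-methoxybenzaldehyde
Product: 2 5-bromo-2-[(tert-butyldimethylsilyl)oxy]-3-methoxybenzaldehyde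
Conditions: TBSCl, imidazole, DMF, rt
Reagents that add atoms: tert-butyldimethylsilyl chloride C[Si](C)(Cl)C(C)(C)C
Why: Silyl ether formation (substitution at silicon) masks the phenol that fluoride must free later and leaves the aldehyde untouched.

Step 2
Reactants: 2 5-bromo-2-[(tert-butyldimethylsilyl)oxy]-3-methoxybenzaldehyde
Product: 4 2-{5-bromo-2-[(tert-butyldimethylsilyl)oxy]-3-methoxyphenyl}acetaldehyde, via methyl enol ether 3 (not isolated)
Conditions: MeOCH2PPh3Cl, KHMDS, THF, 0 °C; then 2 M aq HCl, THF, rt; crude product used directly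
Reagents that add atoms: (methoxymethyl)triphenylphosphonium chloride COC[P+](c1ccccc1)(c1ccccc1)c1ccccc1.[Cl-]; water O
Why: Wittig methoxymethylenation followed by acid hydrolysis of the enol ether gives the one‑carbon homologated aldehyde, and the non‑nucleophilic amide base spares the aryl silyl ether.

Step 3
Reactants: 4 2-{5-bromo-2-[(tert-butyldimethylsilyl)oxy]-3-methoxyphenyl}acetaldehyde
Product: 5 2-{5-bromo-2-[(tert-butyldimethylsilyl)oxy]-3-methoxyphenyl}acetic acid
Conditions: NaClO2, NaH2PO4, 2-methyl-2-butene, t-BuOH/H2O, rt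
Reagents that add atoms: sodium chlorite [Na+].[O-]Cl=O
Why: Pinnick oxidation converts the aldehyde to the acid at buffered mildly acidic pH, which the aryl TBS ether and aryl bromide tolerate.

Step 4
Reactants: 5 2-{5-bromo-2-[(tert-butyldimethylsilyl)oxy]-3-methoxyphenyl}acetic acid; 6 (S)-4-benzyloxazolidin-2-one
Product: 8 (S)-4-benzyl-3-(2-{5-bromo-2-[(tert-butyldimethylsilyl)oxy]-3-methoxyphenyl}acetyl)oxazolidin-2-one, via mixed pivalic anhydride 7 (not isolated)
Conditions: PivCl, Et3N, THF, −20 °C; then LiCl, 6, −20 °C → rt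
Reagents that add atoms: none
Why: Mixed‑anhydride N‑acylation of the oxazolidinone (LiCl/Et3N protocol) gives the Evans imide without a strong base that could turn the arylacetyl unit into a ketene.

Step 5
Reactants: 8 (S)-4-benzyl-3-(2-{5-bromo-2-[(tert-butyldimethylsilyl)oxy]-3-methoxyphenyl}acetyl)oxazolidin-2-one
Product: 10 (S)-4-benzyl-3-[(S)-2-{5-bromo-2-[(tert-butyldimethylsilyl)oxy]-3-methoxyphenyl}propanoyl]oxazolidin-2-one, via sodium Z-enolate 9 (not isolated)
Conditions: NaHMDS, THF, −78 °C; MeI, −78 → −40 °C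
Reagents that add atoms: iodomethane CI
Why: Evans asymmetric alkylation, in which the chelated sodium Z‑enolate is methylated on the face opposite the 4‑benzyl group, sets the (S) benzylic centre (the future C3), and the minor diastereomer is removed by chromatography.

Step 6
Reactants: 10 (S)-4-benzyl-3-[(S)-2-{5-bromo-2-[(tert-butyldimethylsilyl)oxy]-3-methoxyphenyl}propanoyl]oxazolidin-2-one
Product: 11 (S)-2-{5-bromo-2-[(tert-butyldimethylsilyl)oxy]-3-methoxyphenyl}propan-1-ol
Conditions: LiBH4, H2O (1 equiv), Et2O, 0 °C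
Reagents that add atoms: none
Why: Reductive cleavage of the imide by borohydride releases the auxiliary and gives the primary alcohol without epimerising the α‑aryl centre.

Step 7
Reactants: 11 (S)-2-{5-bromo-2-[(tert-butyldimethylsilyl)oxy]-3-methoxyphenyl}propan-1-ol
Product: 12 (S)-2-{5-bromo-2-[(tert-butyldimethylsilyl)oxy]-3-methoxyphenyl}propanal
Conditions: Dess–Martin periodinane, CH2Cl2, 0 °C → rt; used at once without chromatography
Reagents that add atoms: none
Why: Dess–Martin oxidation is near‑neutral, so the configurationally labile α‑aryl aldehyde is obtained without racemisation if it is used immediately.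

Step 8
Reactants: 13 2-hydroxy-3-methoxybenzaldehyde (o-vanillin)
Product: 14 2-(benzyloxy)-3-methoxybenzaldehyde
Conditions: BnBr, K2CO3, DMF, rt
Reagents that add atoms: benzyl bromide BrCc1ccccc1
Why: Williamson etherification installs a temporary group that survives peracid and is removed by hydrogenolysis before bromine is in the ring.

Step 9
Reactants: 14 2-(benzyloxy)-3-methoxybenzaldehyde
Product: 16 2-(benzyloxy)-3-methoxyphenol, via aryl formate 15 (not isolated)
Conditions: mCPBA, CH2Cl2, rt; then K2CO3 (cat.), MeOH, rt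
Reagents that add atoms: 3-chloroperoxybenzoic acid OOC(=O)c1cccc(Cl)c1
Why: Baeyer–Villiger (Dakin‑type) oxidation, in which the electron‑rich aryl group migrates, gives the formate, which is methanolysed to the phenol.

Step 10
Reactants: 16 2-(benzyloxy)-3-methoxyphenol
Product: 17 2-(benzyloxy)-1-methoxy-3-(methoxymethoxy)benzene
Conditions: MOMCl, iPr2NEt, CH2Cl2, 0 °C → rt
Reagents that add atoms: chloromethyl methyl ether COCCl
Why: O‑Alkylation to the MOM acetal gives a group that cannot migrate to the neighbouring oxygen and survives organolithium, fluoride and base.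

Step 11
Reactants: 17 2-(benzyloxy)-1-methoxy-3-(methoxymethoxy)benzene
Product: 18 2-methoxy-6-(methoxymethoxy)phenol
Conditions: H2 (1 atm), 10% Pd/C, EtOAc, rt
Reagents that add atoms: none
Why: Catalytic hydrogenolysis cleaves only the benzyl ether and frees the central hydroxyl.

Step 12
Reactants: 18 2-methoxy-6-(methoxymethoxy)phenol
Product: 19 4-bromo-2-methoxy-6-(methoxymethoxy)phenol
Conditions: NBS (1.0 equiv), MeCN, −20 → 0 °C
Reagents that add atoms: N-bromosuccinimide O=C1CCC(=O)N1Br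
Why: Electrophilic aromatic bromination goes para to the free phenol because both ortho positions are blocked.

Step 13
Reactants: 19 4-bromo-2-methoxy-6-(methoxymethoxy)phenol
Product: 20 [4-bromo-2-methoxy-6-(methoxymethoxy)phenoxy](tert-butyl)dimethylsilane
Conditions: TBSCl, imidazole, DMF, rt
Reagents that add atoms: tert-butyldimethylsilyl chloride C[Si](C)(Cl)C(C)(C)C
Why: Silylation gives the aryl TBS ether that later acts as the fluoride trigger para to the benzylic carbon.

Step 14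
Reactants: 20 [4-bromo-2-methoxy-6-(methoxymethoxy)phenoxy](tert-butyl)dimethylsilane; 12 (S)-2-{5-bromo-2-[(tert-butyldimethylsilyl)oxy]-3-methoxyphenyl}propanal
Product: 23 (1RS,2S)-2-{5-bromo-2-[(tert-butyldimethylsilyl)oxy]-3-methoxyphenyl}-1-{4-[(tert-butyldimethylsilyl)oxy]-3-methoxy-5-(methoxymethoxy)phenyl}propyl acetate, via aryllithium 21 (not isolated), via lithium alkoxide 22 (not isolated)
Conditions: 20 (1.2 equiv), n-BuLi (1.15 equiv), THF, −78 °C; add 12, −78 °C; then Ac2O, −78 → 0 °C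
Reagents that add atoms: acetic anhydride CC(=O)OC(C)=O
Why: Bromine–lithium exchange, 1,2‑addition of the aryllithium to the aldehyde at −78 °C and acetylation of the alkoxide in the flask join the fragments; the new carbinol centre forms as a mixture that becomes planar in step 15, and the (S) centre is untouched.

Step 15
Reactants: 23 (1RS,2S)-2-{5-bromo-2-[(tert-butyldimethylsilyl)oxy]-3-methoxyphenyl}-1-{4-[(tert-butyldimethylsilyl)oxy]-3-methoxy-5-(methoxymethoxy)phenyl}propyl acetate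
Product: 26 (2S,3S)-5-bromo-2-[3,4-dimethoxy-5-(methoxymethoxy)phenyl]-7-methoxy-3-methyl-2,3-dihydro-1-benzofuran, via p-quinone methide 24 (not isolated), via cyclised phenol 25 (not isolated)
Conditions: TBAF (2.2 equiv), THF, 0 °C → rt until cyclisation is complete; then MeI (5 equiv), rt
Reagents that add atoms: iodomethane CI
Why: Fluoride removes both aryl silyl groups, the 4'‑phenoxide expels acetate (1,6‑elimination) to the p‑quinone methide, the ring‑A phenoxide closes the ring by intramolecular 5‑exo oxa‑Michael (1,6‑conjugate) addition anti to the C3 methyl so that C2 becomes (S) and trans under control of the fixed (3S) centre, and the regenerated 4'‑phenoxide is methylated (Williamson).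

Step 16
Reactants: 26 (2S,3S)-5-bromo-2-[3,4-dimethoxy-5-(methoxymethoxy)phenyl]-7-methoxy-3-methyl-2,3-dihydro-1-benzofuran
Product: 27 5-[(2S,3S)-5-bromo-7-methoxy-3-methyl-2,3-dihydro-1-benzofuran-2-yl]-2,3-dimethoxyphenol
Conditions: HCl (cat.), MeOH/THF, rt → 40 °C
Reagents that add atoms: none
Why: Acid‑catalysed acetal exchange removes the MOM group before the acid‑sensitive propenyl group is present, and any reversible C2–O ionisation would return the more stable trans isomer.

Step 17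
Reactants: 27 5-[(2S,3S)-5-bromo-7-methoxy-3-methyl-2,3-dihydro-1-benzofuran-2-yl]-2,3-dimethoxyphenol; 28 (E)-4,4,5,5-tetramethyl-2-(prop-1-en-1-yl)-1,3,2-dioxaborolane
Product: 29 2,3-dimethoxy-5-{(2S,3S)-7-methoxy-3-methyl-5-[(E)-prop-1-en-1-yl]-2,3-dihydro-1-benzofuran-2-yl}phenol
Conditions: Pd(dppf)Cl2 (5 mol %), K2CO3, dioxane/H2O, 80 °C
Reagents that add atoms: none
Why: Suzuki–Miyaura coupling of the aryl bromide with the (E)‑alkenyl boronate keeps the alkene geometry and tolerates the free phenol.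

**Compound list**
1 | 5-bromo-2-hydroxy-3-methoxybenzaldehyde | O=Cc1cc(Br)cc(OC)c1O | starting material
2 | 5-bromo-2-[(tert-butyldimethylsilyl)oxy]-3-methoxybenzaldehyde | O=Cc1cc(Br)cc(OC)c1O[Si](C)(C)C(C)(C)C | intermediate
3 | tert-butyl{4-bromo-2-methoxy-6-[2-methoxyethenyl]phenoxy}dimethylsilane (E/Z mixture, not isolated) | COC=Cc1cc(Br)cc(OC)c1O[Si](C)(C)C(C)(C)C | intermediate
4 | 2-{5-bromo-2-[(tert-butyldimethylsilyl)oxy]-3-methoxyphenyl}acetaldehyde | O=CCc1cc(Br)cc(OC)c1O[Si](C)(C)C(C)(C)C | intermediate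
5 | 2-{5-bromo-2-[(tert-butyldimethylsilyl)oxy]-3-methoxyphenyl}acetic acid | OC(=O)Cc1cc(Br)cc(OC)c1O[Si](C)(C)C(C)(C)C | intermediate
6 | (S)-4-benzyloxazolidin-2-one | O=C1N[C@@H](Cc2ccccc2)CO1 | starting material
7 | 2-{5-bromo-2-[(tert-butyldimethylsilyl)oxy]-3-methoxyphenyl}acetic pivalic anhydride (not isolated) | CC(C)(C)C(=O)OC(=O)Cc1cc(Br)cc(OC)c1O[Si](C)(C)C(C)(C)C | intermediate
8 | (S)-4-benzyl-3-(2-{5-bromo-2-[(tert-butyldimethylsilyl)oxy]-3-methoxyphenyl}acetyl)oxazolidin-2-one | O=C1OC[C@H](Cc2ccccc2)N1C(=O)Cc1cc(Br)cc(OC)c1O[Si](C)(C)C(C)(C)C | intermediate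
9 | sodium (Z)-1-[(S)-4-benzyl-2-oxooxazolidin-3-yl]-2-{5-bromo-2-[(tert-butyldimethylsilyl)oxy]-3-methoxyphenyl}ethen-1-olate (not isolated) | [Na+].[O-]/C(=C\c1cc(Br)cc(OC)c1O[Si](C)(C)C(C)(C)C)N1[C@@H](Cc2ccccc2)COC1=O | intermediate
10 | (S)-4-benzyl-3-[(S)-2-{5-bromo-2-[(tert-butyldimethylsilyl)oxy]-3-methoxyphenyl}propanoyl]oxazolidin-2-one | O=C1OC[C@H](Cc2ccccc2)N1C(=O)[C@@H](C)c1cc(Br)cc(OC)c1O[Si](C)(C)C(C)(C)C | intermediate
11 | (S)-2-{5-bromo-2-[(tert-butyldimethylsilyl)oxy]-3-methoxyphenyl}propan-1-ol | OC[C@@H](C)c1cc(Br)cc(OC)c1O[Si](C)(C)C(C)(C)C | intermediate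
12 | (S)-2-{5-bromo-2-[(tert-butyldimethylsilyl)oxy]-3-methoxyphenyl}propanal | O=C[C@@H](C)c1cc(Br)cc(OC)c1O[Si](C)(C)C(C)(C)C | intermediate
13 | 2-hydroxy-3-methoxybenzaldehyde (o-vanillin) | O=Cc1cccc(OC)c1O | starting material
14 | 2-(benzyloxy)-3-methoxybenzaldehyde | O=Cc1cccc(OC)c1OCc1ccccc1 | intermediate
15 | 2-(benzyloxy)-3-methoxyphenyl formate (not isolated) | O=COc1cccc(OC)c1OCc1ccccc1 | intermediate
16 | 2-(benzyloxy)-3-methoxyphenol | Oc1cccc(OC)c1OCc1ccccc1 | intermediate
17 | 2-(benzyloxy)-1-methoxy-3-(methoxymethoxy)benzene | COCOc1cccc(OC)c1OCc1ccccc1 | intermediate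
18 | 2-methoxy-6-(methoxymethoxy)phenol | COCOc1cccc(OC)c1O | intermediate
19 | 4-bromo-2-methoxy-6-(methoxymethoxy)phenol | COCOc1cc(Br)cc(OC)c1O | intermediate
20 | [4-bromo-2-methoxy-6-(methoxymethoxy)phenoxy](tert-butyl)dimethylsilane | COCOc1cc(Br)cc(OC)c1O[Si](C)(C)C(C)(C)C | intermediate
21 | {4-[(tert-butyldimethylsilyl)oxy]-3-methoxy-5-(methoxymethoxy)phenyl}lithium (not isolated) | [Li]c1cc(OC)c(O[Si](C)(C)C(C)(C)C)c(OCOC)c1 | intermediate
22 | lithium (1RS,2S)-2-{5-bromo-2-[(tert-butyldimethylsilyl)oxy]-3-methoxyphenyl}-1-{4-[(tert-butyldimethylsilyl)oxy]-3-methoxy-5-(methoxymethoxy)phenyl}propan-1-olate (not isolated) | [Li]OC([C@@H](C)c1cc(Br)cc(OC)c1O[Si](C)(C)C(C)(C)C)c1cc(OC)c(O[Si](C)(C)C(C)(C)C)c(OCOC)c1 | intermediate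
23 | (1RS,2S)-2-{5-bromo-2-[(tert-butyldimethylsilyl)oxy]-3-methoxyphenyl}-1-{4-[(tert-butyldimethylsilyl)oxy]-3-methoxy-5-(methoxymethoxy)phenyl}propyl acetate | CC(=O)OC([C@@H](C)c1cc(Br)cc(OC)c1O[Si](C)(C)C(C)(C)C)c1cc(OC)c(O[Si](C)(C)C(C)(C)C)c(OCOC)c1 | intermediate
24 | 4-[(2R)-2-(5-bromo-2-hydroxy-3-methoxyphenyl)propylidene]-2-methoxy-6-(methoxymethoxy)cyclohexa-2,5-dien-1-one (p-quinone methide, present as its phenoxide, not isolated; same spatial arrangement as in 12, the R label is only a CIP priority change) | C[C@H](C=C1C=C(OC)C(=O)C(OCOC)=C1)c1cc(Br)cc(OC)c1O | intermediate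
25 | 4-[(2S,3S)-5-bromo-7-methoxy-3-methyl-2,3-dihydro-1-benzofuran-2-yl]-2-methoxy-6-(methoxymethoxy)phenol (present as its tetrabutylammonium phenoxide, not isolated) | Brc1cc(OC)c2c(c1)[C@H](C)[C@@H](c1cc(OCOC)c(O)c(OC)c1)O2 | intermediate
26 | (2S,3S)-5-bromo-2-[3,4-dimethoxy-5-(methoxymethoxy)phenyl]-7-methoxy-3-methyl-2,3-dihydro-1-benzofuran | Brc1cc(OC)c2c(c1)[C@H](C)[C@@H](c1cc(OCOC)c(OC)c(OC)c1)O2 | intermediate
27 | 5-[(2S,3S)-5-bromo-7-methoxy-3-methyl-2,3-dihydro-1-benzofuran-2-yl]-2,3-dimethoxyphenol | Brc1cc(OC)c2c(c1)[C@H](C)[C@@H](c1cc(O)c(OC)c(OC)c1)O2 | intermediate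
28 | (E)-4,4,5,5-tetramethyl-2-(prop-1-en-1-yl)-1,3,2-dioxaborolane | C/C=C/B1OC(C)(C)C(C)(C)O1 | starting material
29 | 2,3-dimethoxy-5-{(2S,3S)-7-methoxy-3-methyl-5-[(E)-prop-1-en-1-yl]-2,3-dihydro-1-benzofuran-2-yl}phenol | C/C=C/c1cc(OC)c2c(c1)[C@H](C)[C@@H](c1cc(O)c(OC)c(OC)c1)O2 | target

**Step count**
Total step count: 17.
Longest linear sequence: 11 steps (steps 1–7, then 14–17, from compound 1). The other branch (steps 8–13, then 14–17, from compound 13) is 10 steps.

**Steps most likely to fail, with fallbacks**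

Step 15 (fluoride‑triggered quinone methide formation, oxa‑Michael closure and methylation in one flask). The risks are acetyl transfer to the ring‑A phenoxide, direct SN2 closure that gives some cis isomer, and methylation before ring closure is complete. The fallback sets out from 12 and 21 and comes back at 26. The coupling is quenched with aqueous NH4Cl instead of Ac2O to give the free carbinol (1RS,2S)-2-{5-bromo-2-[(tert-butyldimethylsilyl)oxy]-3-methoxyphenyl}-1-{4-[(tert-butyldimethylsilyl)oxy]-3-methoxy-5-(methoxymethoxy)phenyl}propan-1-ol F1. Buffered TBAF/AcOH desilylation then gives the triol (1RS,2S)-2-(5-bromo-2-hydroxy-3-methoxyphenyl)-1-[4-hydroxy-3-methoxy-5-(methoxymethoxy)phenyl]propan-1-ol F2. This is cyclised by acid catalysis (PPTS, CH2Cl2, rt): the p‑hydroxybenzylic alcohol ionises to the O‑protonated quinone methide, which the ring‑A phenol traps to give the trans phenol 25, now isolated. Separate methylation (MeI, K2CO3, acetone) gives 26.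

Step 14 (aryllithium addition to an enolisable, racemisation‑prone α‑aryl aldehyde that also carries an aryl bromide). The fallback sets out from 10 and comes back at 23. Transamidation of 10 (Me(MeO)NH·HCl, AlMe3, CH2Cl2) gives the Weinreb amide (S)-2-{5-bromo-2-[(tert-butyldimethylsilyl)oxy]-3-methoxyphenyl}-N-methoxy-N-methylpropanamide F3. Acylation of aryllithium 21 with it at −78 °C and a cold acidic quench give the ketone (S)-2-{5-bromo-2-[(tert-butyldimethylsilyl)oxy]-3-methoxyphenyl}-1-{4-[(tert-butyldimethylsilyl)oxy]-3-methoxy-5-(methoxymethoxy)phenyl}propan-1-one F4. This is reduced at once at −78 °C (L‑Selectride) to the alkoxide 22, which is acetylated in the flask to 23.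

Step 2 (Wittig homologation and acidic enol‑ether hydrolysis next to an aryl silyl ether, giving a fragile arylacetaldehyde). The fallback sets out from 2 and comes back at 5. Methylenation (Ph3PCH3Br, KHMDS) gives the styrene tert-butyl(4-bromo-2-ethenyl-6-methoxyphenoxy)dimethylsilane F5. Anti‑Markovnikov hydroboration–oxidation (9‑BBN; NaBO3) gives the alcohol 2-{5-bromo-2-[(tert-butyldimethylsilyl)oxy]-3-methoxyphenyl}ethan-1-ol F6. TEMPO/PhI(OAc)2 oxidation in MeCN/H2O gives acid 5 without passing through an isolated arylacetaldehyde.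

**Further compounds**
F1 | step 15 | (1RS,2S)-2-{5-bromo-2-[(tert-butyldimethylsilyl)oxy]-3-methoxyphenyl}-1-{4-[(tert-butyldimethylsilyl)oxy]-3-methoxy-5-(methoxymethoxy)phenyl}propan-1-ol | OC([C@@H](C)c1cc(Br)cc(OC)c1O[Si](C)(C)C(C)(C)C)c1cc(OC)c(O[Si](C)(C)C(C)(C)C)c(OCOC)c1
F2 | step 15 | (1RS,2S)-2-(5-bromo-2-hydroxy-3-methoxyphenyl)-1-[4-hydroxy-3-methoxy-5-(methoxymethoxy)phenyl]propan-1-ol | OC([C@@H](C)c1cc(Br)cc(OC)c1O)c1cc(OC)c(O)c(OCOC)c1
F3 | step 14 | (S)-2-{5-bromo-2-[(tert-butyldimethylsilyl)oxy]-3-methoxyphenyl}-N-methoxy-N-methylpropanamide | CON(C)C(=O)[C@@H](C)c1cc(Br)cc(OC)c1O[Si](C)(C)C(C)(C)C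
F4 | step 14 | (S)-2-{5-bromo-2-[(tert-butyldimethylsilyl)oxy]-3-methoxyphenyl}-1-{4-[(tert-butyldimethylsilyl)oxy]-3-methoxy-5-(methoxymethoxy)phenyl}propan-1-one | O=C([C@@H](C)c1cc(Br)cc(OC)c1O[Si](C)(C)C(C)(C)C)c1cc(OC)c(O[Si](C)(C)C(C)(C)C)c(OCOC)c1
F5 | step 2 | tert-butyl(4-bromo-2-ethenyl-6-methoxyphenoxy)dimethylsilane | C=Cc1cc(Br)cc(OC)c1O[Si](C)(C)C(C)(C)C
F6 | step 2 | 2-{5-bromo-2-[(tert-butyldimethylsilyl)oxy]-3-methoxyphenyl}ethan-1-ol | OCCc1cc(Br)cc(OC)c1O[Si](C)(C)C(C)(C)C
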